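The readings are simulated for an exercise; scatter was added.

12 min was the time you asked about, and the first thing I looked at was whether the extra solid reagent in this flask would show in the yield.

| flask | left-handed substrate | right-handed substrate | solid reagent | remark | time |
|---|---|---|---|---|---|
| epsilon | 14 mM | 14 mM | 2 equiv | run made earlier |  |
| theta | 14 mM | 14 mM | 3 equiv | run made earlier |  |
| eta | 28 mM | 28 mM | 4 equiv | run made earlier |  |
| flask | 14 mM | 14 mM | 4.00 equiv |  | 12 min |

- epsilon (time / min: left-handed product / %): 0.500: 0; 1.33: 3; 3.00: 8; 8.00: 20
- theta (time / min: left-handed product / %): 0.500: 1; 1.33: 5; 3.00: 7; 8.00: 20
- eta (time / min: left-handed product / %): 2.00: 6; 4.00: 10; 5.00: 9; 8.00: 19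

(scatter of a reading: 1.5 percentage points)

- partner is single-handed; left-handed substrate and right-handed substrate are mirror images of each other, charged as a racemate, each of them at the stated concentration
- solid reagent is a solid; its amount is given per volume of the solution
- what was read earlier has a scatter of 1.5 percentage points, one standard deviation
- at the start none of the solid reagent is in solution
- partner is what solid reagent becomes in solution
- the handed part of partner does not stay in what it makes, so the products of the two hands are mirror images too

1. how much left-handed product there is at 12 min, in percent of the left-handed substrate and right-handed substrate together charged
2. concentration of partner in solution at 80 s, in percent of saturation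
3. the change that raises the amount of left-handed product at 12 min, in percent of the left-handed substrate and right-handed substrate together charged most ("none" if none brings more than 2 percentage points) (elm / birch / none)
4. amount of left-handed product at 12 min, in percent of the left-handed substrate and right-handed substrate together charged, after elm

- elm: doubling the solubility of the solid reagent, all else as stated
- birch: doubling the dissolution coefficient of the solid reagent, all else as stated

I held that question against the readings at 8.00 min. The epsilon run with 2 equiv read 20%, the theta run with 3 equiv read 20%, and the eta run, charged at twice the strength with 4 equiv, read 19%. These gaps lay within the scatter of 1.5 percentage points, so I saw no gain from more solid.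

I took the symmetric case as my zero. Each hand was half of the charge, so I assumed for this reckoning that each substrate fed its own product, took that half as my scale for left-handed product, and followed the fraction of it not yet read as product. In the epsilon run that fraction read 0.840 at 3.00 min and 0.600 at 8.00 min. I called the fall of its logarithm per minute the draw, 0.0673 /min, a pseudo-first-order rate constant read with the scatter of those readings. Carried on to 12 min, the draw gave me 27.1%, which was above the forecast.

The forecast gave 26.5% (24.5% to 29%), 89% of saturation at 80 s (75% to 97%), elm as the best change, and 39% after it (34% to 42%). Its ground was that “excess solid doesn't matter and the dissolved partner is capped at saturation”.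

    partner + left-handed substrate → left-handed product (k = 0.160 /M/s)
    partner + right-handed substrate → right-handed product (k = 0.0940 /M/s)
    left-handed substrate ⇌ achiral form (K = 0.0200, k = 0.00150 /s)
    right-handed substrate ⇌ achiral form (K = 0.0200, k = 0.00150 /s)
    achiral form → waste (k = 0.00810 /s)
    solid reagent ⇌ partner, rate k6*(cs6 - [partner]) while solid is left; crystals form when [partner] > cs6 (solubility = 7.60 mM, k = 0.0380 /s)

The flask gave 27.0%, with 88.5% of saturation at 80 s, and elm was best, reaching 40.2%. The draw left 45.8% of the left-handed substrate at 12 min, and this flask held 46% of its charge. Carried to the neighbouring flask read at 50 min, the draw gave 48.2% of the charge as left-handed product, and that flask held 50.8%, more than half of the charge.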